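**Plan**

- Retrosynthetic cuts: the C11 acetate (exchanged for a TBS ether), the C5=C6 alkene (taken back to an alkyne and cut by alkyne metathesis), the O15–C1 ester bond, the C7–C8 and C12–C13 bonds (three-component coupling on a cyclopentenone), and C14–C15 (acetylide acylation).
- Forward order: the ω-chain iodide 11 is built from (Z)-hex-3-enoic acid; 11, enone 14 and 1-iodobut-2-yne 13 are joined in one pot on the five-membered ring; O15 is acylated with hept-5-ynoic acid; the 13-membered lactone ring is closed at C5≡C6; semihydrogenation and a TBS-to-acetate exchange at O11 finish the route.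
- Enabling feature: the C5–C6 cis-alkene lies in the 13-membered ring (O15, C1 to C8, C12 to C15), three CH2 groups from the ester carbonyl C1 and one CH2 from C8, away from the stereocentres C8, C11, C12 and C15. A ring of this size can hold a triple bond, so the alkene can be made as a cycloalkyne from two methyl-capped alkynes and then reduced.
- Stereochemistry: C11 comes from enone 14; C12 and C8 from anti conjugate addition and anti enolate alkylation; C15 from asymmetric transfer hydrogenation of ynone 6; 17Z from acid 1; 13E from hydrozirconation; 5Z from syn semihydrogenation.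

Key step: step 11

Assumption: prostanoid numbering is used throughout (C1 lactone carbonyl, C8 to C12 five-membered ring, C15 lactone carbinol), and the (S,S)-TsDPEN ruthenium catalyst is taken to give the (S)-propargylic alcohol, as it does with simpler alkynyl ketones.

**Route**

Step 1
Reactants: 1 (Z)-hex-3-enoic acid
Product: 3 (Z)-N-methoxy-N-methylhex-3-enamide, via acyl imidazolide 2 (not isolated)
Conditions: CDI, CH2Cl2, 0 °C to rt; then MeNH(OMe)·HCl, rt
Reagents that add atoms: N,O-dimethylhydroxylamine hydrochloride, CNOC.Cl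
Why: Amide coupling through the acyl imidazolide gives the Weinreb amide under near-neutral conditions, so neither a ketene nor migration of the 3Z alkene into conjugation is expected.

Step 2
Reactants: 3 (Z)-N-methoxy-N-methylhex-3-enamide; 4 lithium (trimethylsilyl)acetylide (commercial THF solution)
Product: 6 (Z)-1-(trimethylsilyl)oct-5-en-1-yn-3-one, via lithium hemiaminal adduct 5 (not isolated)
Conditions: 4 (1.3 equiv), THF, −78 to −20 °C; poured into cold 1 M HCl
Reagents that add atoms: none
Why: Weinreb ketone synthesis, in which the acetylide adds once to give the N,O-chelated tetrahedral adduct 5 that collapses to the ynone only on the acidic quench, which also keeps the released amine protonated and away from the ynone.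

Step 3
Reactants: 6 (Z)-1-(trimethylsilyl)oct-5-en-1-yn-3-one
Product: 7 (S,Z)-1-(trimethylsilyl)oct-5-en-1-yn-3-ol
Conditions: Ru[(S,S)-TsNCH(Ph)CH(Ph)NH](η6-p-cymene) (1 mol%), i-PrOH, rt
Reagents that add atoms: none
Why: Noyori asymmetric transfer hydrogenation of an α,β-acetylenic ketone, in which the (S,S)-ligand delivers hydride through the six-membered Ru–H/N–H transition state with the alkynyl group in the place usually taken by an aryl group, which should set the 3S carbinol (the later C15); the base-free catalyst leaves the skipped Z-alkene in place and does not reduce isolated alkenes.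

Step 4
Reactants: 7 (S,Z)-1-(trimethylsilyl)oct-5-en-1-yn-3-ol
Product: 8 (S,Z)-oct-5-en-1-yn-3-ol
Conditions: K2CO3 (0.2 equiv), MeOH, 0 °C to rt
Reagents that add atoms: none
Why: Base-catalysed methanolysis of the C(sp)–Si bond (protiodesilylation) frees the terminal alkyne without touching the carbinol centre.

Step 5
Reactants: 8 (S,Z)-oct-5-en-1-yn-3-ol
Product: 9 (S,Z)-3-(triethylsilyloxy)oct-5-en-1-yne
Conditions: TESCl, imidazole, CH2Cl2, 0 °C
Reagents that add atoms: chlorotriethylsilane, CC[Si](Cl)(CC)CC
Why: Imidazole-promoted silylation of the secondary alcohol; the triethylsilyl ether is chosen because it can later be removed in the presence of the TBS ether at O11.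

Step 6
Reactants: 9 (S,Z)-3-(triethylsilyloxy)oct-5-en-1-yne
Product: 11 (3S,1E,5Z)-1-iodo-3-(triethylsilyloxy)octa-1,5-diene, via alkenylzirconocene chloride 10 (not isolated)
Conditions: Cp2Zr(H)Cl (1.2 equiv), THF, rt, dark; then I2, 0 °C; aq. Na2S2O3
Reagents that add atoms: iodine, II
Why: Schwartz hydrozirconation adds Zr–H syn across the terminal alkyne, with zirconium at the terminal carbon, far faster than across the internal Z-alkene, and iododezirconation with retention gives the E-alkenyl iodide.

Step 7
Reactants: 12 1-bromobut-2-yne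
Product: 13 1-iodobut-2-yne
Conditions: NaI, acetone, rt, dark; used freshly
Reagents that add atoms: sodium iodide, [Na+].[I-]
Why: Finkelstein halide exchange (SN2), driven by precipitation of NaBr from acetone.

Step 8
Reactants: 11 (3S,1E,5Z)-1-iodo-3-(triethylsilyloxy)octa-1,5-diene; 13 1-iodobut-2-yne; 14 (R)-4-(tert-butyldimethylsilyloxy)cyclopent-2-en-1-one
Product: 18 (2R,3R,4R)-2-(but-2-yn-1-yl)-4-(tert-butyldimethylsilyloxy)-3-[(3S,1E,5Z)-3-(triethylsilyloxy)octa-1,5-dien-1-yl]cyclopentan-1-one, via alkenyllithium 15 (not isolated), via lithium alkenyldimethylzincate 16 (not isolated), via zinc enolate 17 (not isolated)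
Conditions: 11, t-BuLi (2 equiv), Et2O, −78 °C; Me2Zn, THF, −78 to 0 °C; 14, THF, −78 °C; HMPA, 13 (5 equiv), −78 to −40 °C; aq. NH4Cl
Reagents that add atoms: none
Why: Noyori three-component coupling, in which iodine–lithium exchange keeps the alkene geometry, the mixed triorganozincate transfers the alkenyl group in a conjugate addition anti to the C11 silyloxy group (sets C12), and the zinc enolate is C-alkylated by the propargylic iodide anti to the new C12 side chain (sets C8), giving the trans,trans-cyclopentanone.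

Step 9
Reactants: 18 the 11-O-TBS, 15-O-TES but-2-ynyl ketone
Product: 19 (2R,3R,4R)-2-(but-2-yn-1-yl)-4-(tert-butyldimethylsilyloxy)-3-[(3S,1E,5Z)-3-hydroxyocta-1,5-dien-1-yl]cyclopentan-1-one
Conditions: PPTS (0.2 equiv), MeOH/CH2Cl2, 0 °C
Reagents that add atoms: none
Why: Acid-catalysed methanolysis cleaves the more labile triethylsilyl ether selectively over the TBS ether, under conditions too mild for β-elimination of the C11 silyloxy group.

Step 10
Reactants: 19 the 15-alcohol; 20 hept-5-ynoic acid
Product: 22 (3S,1E,5Z)-1-[(1R,2R,5R)-2-(but-2-yn-1-yl)-5-(tert-butyldimethylsilyloxy)-3-oxocyclopentyl]octa-1,5-dien-3-yl hept-5-ynoate, via O-acylisourea 21 (not isolated)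
Conditions: DCC, DMAP (0.1 equiv), CH2Cl2, 0 °C to rt
Reagents that add atoms: none
Why: Steglich esterification through the O-acylisourea acylates O15 without breaking the C15–O bond, so the configuration is retained, and the small amount of DMAP limits the risk of β-elimination.

Step 11
Reactants: 22 the diyne ester (C8 but-2-ynyl, O15 hept-5-ynoate, 11-O-TBS, 9-ketone)
Product: 23 5,6-didehydro macrolactone (13-membered cycloalkyne, 11-O-TBS; 8R,11R,12R,15S)
Conditions: Mo(≡CC6H4OMe-4)(OSiPh3)3 (5 mol%), powdered 5 Å MS, toluene (0.002 M), rt to 50 °C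
Reagents that add atoms: none
Why: Ring-closing alkyne metathesis: the alkylidyne of hexavalent molybdenum takes up one methyl-capped alkyne of 22 by [2+2] cycloaddition to a metallacyclobutadiene, cycloreversion releases the cap and leaves a substrate-bound alkylidyne, and the same sequence with the second alkyne forms C5≡C6 and expels but-2-yne. The closest known reaction type is the ring-closing alkyne metathesis of ester-tethered diynes to macrocyclic cycloalkynes, prostaglandin-type lactones included. The 13-membered ring closes by end-to-end union of the two chain termini under high dilution, with the new triple bond inside a ring large enough to hold it. No stereocentre is formed, and C8, C11, C12 and C15 are not touched. The step needs alkyne-over-alkene chemoselectivity and ring closure over oligomerisation: the alkylidyne ignores the 13E and 17Z alkenes, the ketone, the ester and the silyl ether, the adjacent side chains on C8 and C12 with the E-13,14 alkene keep the two alkynes within reach, and the 5 Å sieves trap but-2-yne so that the closure is not reversed.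

Step 12
Reactants: 23 the cycloalkyne
Product: 24 (5Z,13E,17Z)-macrolactone 11-O-TBS ether (PGE3 1,15-lactone 11-O-TBS ether)
Conditions: H2 (1 atm), Pd/CaCO3 poisoned with Pb(OAc)2, quinoline, EtOAc, rt, stopped after one equivalent of H2
Reagents that add atoms: none
Why: Lindlar semihydrogenation delivers H2 syn from the poisoned palladium surface to the strongly adsorbed alkyne and gives the 5Z alkene, while the 13E and 17Z alkenes should not compete on the lead- and quinoline-poisoned surface.

Step 13
Reactants: 24 the 11-O-TBS lactone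
Product: 25 PGE3 1,15-lactone (11-alcohol)
Conditions: HF·pyridine, pyridine, THF, 0 °C
Reagents that add atoms: none
Why: Fluoride-mediated desilylation under buffered acidic conditions removes the secondary TBS ether without base-induced β-elimination to the cyclopentenone or opening of the lactone.

Step 14
Reactants: 25 PGE3 1,15-lactone
Product: 26 PGE3 1,15-lactone 11-acetate (target)
Conditions: Ac2O, pyridine, CH2Cl2, 0 °C
Reagents that add atoms: acetic anhydride, CC(=O)OC(C)=O
Why: Pyridine-mediated O-acetylation of the secondary C11 alcohol at low temperature and without DMAP, which should keep the β-acetoxy ketone from eliminating.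

**Compound list**

1 | (Z)-hex-3-enoic acid | CC/C=C\CC(=O)O | starting material
2 | (Z)-1-(imidazol-1-yl)hex-3-en-1-one (acyl imidazolide) | CC/C=C\CC(=O)n1ccnc1 | intermediate
3 | (Z)-N-methoxy-N-methylhex-3-enamide | CC/C=C\CC(=O)N(C)OC | intermediate
4 | lithium (trimethylsilyl)acetylide | [Li]C#C[Si](C)(C)C | starting material
5 | lithium (Z)-3-[methoxy(methyl)amino]-1-(trimethylsilyl)oct-5-en-1-yn-3-olate | CC/C=C\CC(O[Li])(C#C[Si](C)(C)C)N(C)OC | intermediate
6 | (Z)-1-(trimethylsilyl)oct-5-en-1-yn-3-one | CC/C=C\CC(=O)C#C[Si](C)(C)C | intermediate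
7 | (S,Z)-1-(trimethylsilyl)oct-5-en-1-yn-3-ol | CC/C=C\C[C@H](O)C#C[Si](C)(C)C | intermediate
8 | (S,Z)-oct-5-en-1-yn-3-ol | CC/C=C\C[C@H](O)C#C | intermediate
9 | (S,Z)-3-(triethylsilyloxy)oct-5-en-1-yne | CC/C=C\C[C@H](O[Si](CC)(CC)CC)C#C | intermediate
10 | chlorobis(cyclopentadienyl)[(3S,1E,5Z)-3-(triethylsilyloxy)octa-1,5-dien-1-yl]zirconium | CC/C=C\C[C@H](O[Si](CC)(CC)CC)/C=C/[Zr](Cl)(C1C=CC=C1)C1C=CC=C1 | intermediate
11 | (3S,1E,5Z)-1-iodo-3-(triethylsilyloxy)octa-1,5-diene | CC/C=C\C[C@H](O[Si](CC)(CC)CC)/C=C/I | intermediate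
12 | 1-bromobut-2-yne | CC#CCBr | starting material
13 | 1-iodobut-2-yne | CC#CCI | intermediate
14 | (R)-4-(tert-butyldimethylsilyloxy)cyclopent-2-en-1-one | O=C1C[C@@H](O[Si](C)(C)C(C)(C)C)C=C1 | starting material
15 | [(3S,1E,5Z)-3-(triethylsilyloxy)octa-1,5-dien-1-yl]lithium | CC/C=C\C[C@H](O[Si](CC)(CC)CC)/C=C/[Li] | intermediate
16 | lithium dimethyl[(3S,1E,5Z)-3-(triethylsilyloxy)octa-1,5-dien-1-yl]zincate | CC/C=C\C[C@H](O[Si](CC)(CC)CC)/C=C/[Zn-](C)C.[Li+] | intermediate
17 | lithium dimethylzincate enolate (C8=C9) of the (11R,12R) conjugate adduct | CC/C=C\C[C@H](O[Si](CC)(CC)CC)/C=C/[C@H]1[C@H](O[Si](C)(C)C(C)(C)C)CC(O[Zn-](C)C)=C1.[Li+] | intermediate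
18 | (2R,3R,4R)-2-(but-2-yn-1-yl)-4-(tert-butyldimethylsilyloxy)-3-[(3S,1E,5Z)-3-(triethylsilyloxy)octa-1,5-dien-1-yl]cyclopentan-1-one | CC/C=C\C[C@H](O[Si](CC)(CC)CC)/C=C/[C@H]1[C@H](O[Si](C)(C)C(C)(C)C)CC(=O)[C@@H]1CC#CC | intermediate
19 | (2R,3R,4R)-2-(but-2-yn-1-yl)-4-(tert-butyldimethylsilyloxy)-3-[(3S,1E,5Z)-3-hydroxyocta-1,5-dien-1-yl]cyclopentan-1-one | CC/C=C\C[C@H](O)/C=C/[C@H]1[C@H](O[Si](C)(C)C(C)(C)C)CC(=O)[C@@H]1CC#CC | intermediate
20 | hept-5-ynoic acid | CC#CCCCC(=O)O | starting material
21 | O-(hept-5-ynoyl)-N,N'-dicyclohexylisourea | CC#CCCCC(=O)OC(=NC1CCCCC1)NC1CCCCC1 | intermediate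
22 | (3S,1E,5Z)-1-[(1R,2R,5R)-2-(but-2-yn-1-yl)-5-(tert-butyldimethylsilyloxy)-3-oxocyclopentyl]octa-1,5-dien-3-yl hept-5-ynoate | CC/C=C\C[C@H](OC(=O)CCCC#CC)/C=C/[C@H]1[C@H](O[Si](C)(C)C(C)(C)C)CC(=O)[C@@H]1CC#CC | intermediate
23 | 5,6-didehydro-PGE3 1,15-lactone 11-O-TBS ether (13-membered cycloalkyne; 8R,11R,12R,15S) | CC/C=C\C[C@H]1/C=C/[C@H]2[C@H](O[Si](C)(C)C(C)(C)C)CC(=O)[C@@H]2CC#CCCCC(=O)O1 | intermediate
24 | PGE3 1,15-lactone 11-O-TBS ether (5Z,13E,17Z) | CC/C=C\C[C@H]1/C=C/[C@H]2[C@H](O[Si](C)(C)C(C)(C)C)CC(=O)[C@@H]2C/C=C\CCCC(=O)O1 | intermediate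
25 | PGE3 1,15-lactone (11-alcohol) | CC/C=C\C[C@H]1/C=C/[C@H]2[C@H](O)CC(=O)[C@@H]2C/C=C\CCCC(=O)O1 | intermediate
26 | PGE3 1,15-lactone 11-acetate (8R,11R,12R,15S; 5Z,13E,17Z) | CC/C=C\C[C@H]1/C=C/[C@H]2[C@H](OC(C)=O)CC(=O)[C@@H]2C/C=C\CCCC(=O)O1 | target

**Step count**

Total: 14 steps. Longest linear sequence: 13 steps (steps 1 to 6 and 8 to 14); step 7 is a one-step side branch.

**Steps most likely to fail**

Step 8. Proton transfer between the zinc enolate and the product ketone, or slow C-alkylation, could leave the simple conjugate adduct or lead to loss of the C11 silyloxy group by β-elimination. The fallback sets out from enolate 17, generated as in step 8, and replaces alkylation by an aldol reaction followed by radical deoxygenation. The enolate is trapped at −78 °C with but-2-ynal, a far more reactive electrophile, to give the C7 carbinol aldol adduct F1 as an epimer mixture at C7. The alcohol is converted with phenyl chlorothionoformate, pyridine and catalytic DMAP into the phenyl thionocarbonate F2. Barton–McCombie reduction with Bu3SnH and AIBN in toluene at 80 °C removes the C7 oxygen and returns to the route at 18.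

Step 11. Intermolecular metathesis to oligomers could outrun closure of the 13-membered ring. The fallback sets out from 18 and 20 and closes the ring at the O15–C1 ester bond instead. Acid 20 is esterified (MeOH, catalytic H2SO4) to methyl hept-5-ynoate F3. Alkyne cross-metathesis of 18 with an excess of F3, using the same molybdenum alkylidyne and 5 Å sieves, gives the open-chain 5,6-didehydro methyl ester F4 (11-O-TBS, 15-O-TES). PPTS in methanol frees the 15-hydroxy ester F5. Porcine liver esterase at pH 7 hydrolyses the methyl ester to the seco acid F6 without touching the β-silyloxy ketone. Shiina macrolactonisation (2-methyl-6-nitrobenzoic anhydride, DMAP, CH2Cl2, high dilution) returns to the route at 23.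

Step 2. The acetylide could deprotonate the doubly activated C2 methylene of the amide instead of adding, or the Z-alkene could migrate into conjugation with the new ynone. The fallback sets out from 3 and forms the C14–C15 bond at the aldehyde oxidation level. Reduction with i-Bu2AlH at −78 °C, with a potassium sodium tartrate (KNaC4H4O6) work-up, gives (Z)-hex-3-enal F7, which is used at once. Addition of acetylide 4 at −78 °C, where 1,2-addition to the aldehyde should outpace enolisation, gives the racemic carbinol (Z)-1-(trimethylsilyl)oct-5-en-1-yn-3-ol F8. Oxidation with Dess–Martin periodinane buffered with NaHCO3 returns to the route at 6.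

**Further compounds**

F1 | step 8 | (2S,3R,4R)-4-(tert-butyldimethylsilyloxy)-2-(1-hydroxybut-2-yn-1-yl)-3-[(3S,1E,5Z)-3-(triethylsilyloxy)octa-1,5-dien-1-yl]cyclopentan-1-one (C7 epimer mixture) | CC/C=C\C[C@H](O[Si](CC)(CC)CC)/C=C/[C@H]1[C@H](O[Si](C)(C)C(C)(C)C)CC(=O)[C@@H]1C(O)C#CC
F2 | step 8 | O-phenyl thionocarbonate of F1 at the C7 oxygen | CC/C=C\C[C@H](O[Si](CC)(CC)CC)/C=C/[C@H]1[C@H](O[Si](C)(C)C(C)(C)C)CC(=O)[C@@H]1C(OC(=S)Oc2ccccc2)C#CC
F3 | step 11 | methyl hept-5-ynoate | CC#CCCCC(=O)OC
F4 | step 11 | methyl 7-[(1R,2R,3R)-3-(tert-butyldimethylsilyloxy)-5-oxo-2-[(3S,1E,5Z)-3-(triethylsilyloxy)octa-1,5-dien-1-yl]cyclopentyl]hept-5-ynoate | CC/C=C\C[C@H](O[Si](CC)(CC)CC)/C=C/[C@H]1[C@H](O[Si](C)(C)C(C)(C)C)CC(=O)[C@@H]1CC#CCCCC(=O)OC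
F5 | step 11 | methyl 7-[(1R,2R,3R)-3-(tert-butyldimethylsilyloxy)-2-[(3S,1E,5Z)-3-hydroxyocta-1,5-dien-1-yl]-5-oxocyclopentyl]hept-5-ynoate | CC/C=C\C[C@H](O)/C=C/[C@H]1[C@H](O[Si](C)(C)C(C)(C)C)CC(=O)[C@@H]1CC#CCCCC(=O)OC
F6 | step 11 | 7-[(1R,2R,3R)-3-(tert-butyldimethylsilyloxy)-2-[(3S,1E,5Z)-3-hydroxyocta-1,5-dien-1-yl]-5-oxocyclopentyl]hept-5-ynoic acid | CC/C=C\C[C@H](O)/C=C/[C@H]1[C@H](O[Si](C)(C)C(C)(C)C)CC(=O)[C@@H]1CC#CCCCC(=O)O
F7 | step 2 | (Z)-hex-3-enal | CC/C=C\CC=O
F8 | step 2 | racemic (Z)-1-(trimethylsilyl)oct-5-en-1-yn-3-ol | CC/C=C\CC(O)C#C[Si](C)(C)C
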